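- Start with a leftover: at 30.0 h the midnight run, charged like birch, shows 33% target and 48% over-reaction product, so 19.0% of the starting material stands in neither column.

| flask | starting material | protic impurity | remark | time |
|---|---|---|---|---|
| midnight | 0.050 M | 0.025 M | run made earlier |  |
| summer | 0.070 M | 0.025 M | run made earlier |  |
| spring | 0.11 M | 0.025 M | run made earlier |  |
| noon | 0.050 M | 0.038 M | run made earlier |  |
| alder | 0.050 M | 0.0250 M | a single well-mixed tank run continuously and read at steady state, 50 h in it on average |  |
| cedar | 0.050 M | 0.0250 M | plug flow through a tube for 50 h, no back-mixing | 50 h |
| ash | 0.050 M (fed, over 40.0 h) | 0.0250 M | a stirred flask in which starting material is dosed at a steady rate over 40.0 h without added volume, worked up at 50 h | 50 h |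
| birch | 0.050 M | 0.0250 M | a closed flask charged with all of it at once and left for 50 h | 50 h |

- midnight (time / h: target / %, over-reaction product / %): 2.50: 53, 3; 6.00: 63, 7; 12.0: 58, 24; 30.0: 33, 48
- summer (time / h: target / %, over-reaction product / %): 15.0: 52, 25; 30.0: 34, 46; 50.0: 20, 65; 60.0: 17, 69
- spring (time / h: target / %, over-reaction product / %): 8.00: 55, 11; 20.0: 41, 27; 40.0: 26, 45; 60.0: 18, 60
- noon (time / h: target / %, over-reaction product / %): 15.0: 49, 30; 30.0: 30, 47; 50.0: 18, 60; 60.0: 13, 69

(standard deviation of a reading: 1.5 percentage points)

- the stated concentrations are those of everything mixed, before any reaction; amounts are the same in each set-up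
- the feed brings no volume worth counting
- the earlier runs were made in a closed, stirred flask
- a reading or a percentage of target counts all its forms, free or not

- the set-up with the highest share of target in all that became target or over-reaction product, at the outlet or at the end ("none" if the first two lie within 2 percentage points) (alder / cedar / ash / birch / none)
- share of target in all that became target or over-reaction product, at the outlet or at the end, alder
- share of target in all that became target or over-reaction product, at the outlet or at the end, cedar
- share of target in all that became target or over-reaction product, at the outlet or at the end, ash
- share of target in all that became target or over-reaction product, at the outlet or at the end, birch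

- The share asked for, the selectivity, keeps that leftover off its books, so you need one entry: what becomes of a target molecule once it is born.
- From 12.0 h to 30.0 h the midnight sum of the two columns goes from 82.0% to 81.0%, while the share falls from 70.7% to 40.7%, so the entry is a transfer from target to over-reaction product.
- Those two shares give the ageing rate, the fraction of target lost per hour, 0.0306 /h, a reading that carries the scatter. A molecule of age a stays target with chance e^(-rate × a).
- Birth is quick: the midnight run already holds 56.0% in the two columns at 2.50 h, far shorter than the mean life of 32.7 h. So count birch and cedar as born at the start, which gives 21.6% for each.
- In alder, ages spread around the 50 h average, and 1/(1 + rate × time) gives 39.5%.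
- In ash, you count births as spread evenly over the feed and set aside any that trail it, so the reckoned ages run from 10.0 h to 50 h. The mean chance is 42.4%, which makes ash your pick.
- The forecast chose ash with 41% for alder, 24% for cedar, 46% for ash and 24% for birch, saying “Ash still looks best, narrowly.”
- The flask gives ash, with 36.9% for alder, 22.7% for cedar, 41.6% for ash and 22.7% for birch.

    starting material ⇌ target + released group (K = 0.130 M, k = 1.10 × 10⁻⁴ /s)
    starting material + target ⇌ idle adduct, settled at all times (K = 8.60 /M)
    starting material + protic impurity → quenched substrate (k = 1.20 × 10⁻⁴ /M/s)
    target → over-reaction product (k = 1.00 × 10⁻⁵ /s)

- At the end of the ash feed, 40.0 h, the flask held 16.4% starting material, 42.1% target and 34.8% over-reaction product. By 50.0 h ash stood at 11.0%, 34.2% and 48.1%, with target still passing into over-reaction product. The sum of target and over-reaction product in ash rose from 76.9% to 82.3% over those hours, so births went on after the feed. Your ageing rate lands 0.80 percentage points from the computed ash share and 2.6 points from alder.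
- Read the same ash flask at 5.0 d: counted the same way, with births over the feed, the reckoned ages run from 80.0 h to 120 h, so the ageing rate gives 4.96%. The computed share is 5.33%.

(The data stem from a simulated flask for substances that don't exist; scatter was added.)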